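The ash run gives two rates, and two chemists read them differently.

in all of them: enzyme 0.01 mol%
- maple: substrate 11 mM; run made earlier
- ash: substrate 18 mM; run made earlier
- teal: substrate 19 mM; time 25 h
- violet: substrate 30 mM; time 8.0 h

| run | time / h | target / % | substrate / % |
|---|---|---|---|
| maple | 3.00 | 12.1 | 89.0 |
| maple | 6.00 | 22.8 | 76.3 |
| maple | 10.0 | 37.6 | 65.6 |
| maple | 12.0 | 40.1 | 58.7 |
| ash | 1.50 | 5.5 | 92.6 |
| ash | 4.00 | 15.0 | 84.3 |
| ash | 8.00 | 31.8 | 69.7 |
| ash | 12.0 | 45.6 | 55.9 |

(readings scatter by 1 percentage point)

- which one finishes higher in amount of target, in percent of the substrate charged ("neither" within 2 percentage points) (teal / violet / neither)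
- amount of target at the end, in percent of the substrate charged, teal
- amount of target at the end, in percent of the substrate charged, violet

One reads the ash run as nearly a straight line. The forecast is that view's: “Ash is nearly linear at about 3.8%/h down to 56% substrate, so it is not first order in substrate.” It puts teal at 85% (72% to 95%) and violet at 32% (26% to 36%), with teal higher. Its violet figure is what a straight line through the last two ash readings gives at that time.

I compare rates at two moments instead. In the ash run, substrate fell by 0.0393 h⁻¹ of the charge up to 4.00 h, with a mean of 92.1% left. Between 8.00 h and 12.0 h it fell by 0.0345 h⁻¹, with 62.8% left. The rate therefore drifted down, but more slowly than the substrate did.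

The apparent reaction order n, the logarithm of the rate ratio divided by the logarithm of the ratio of substrate left, is 0.336, a reading through a scatter of 1 percentage point. Writing the rate as r₀sⁿ, with s the fraction of substrate left, gives r₀ = 0.0403 h⁻¹ and s^(1−n) = 1 − (1−n)r₀t. Carried over unchanged from ash, this gives teal 81.1% and violet 30.5%. So I also expect teal higher, but less high than the forecast does.

The flasks give teal 77.7% and violet 30.2%, so teal finishes higher. On teal the order reckoning lands nearer, with the forecast 7.3 points high. The straight-line view keeps the early stretch: in violet, with 70% of the substrate left, the forecast is 1.8 points off.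

    substrate + enzyme → target + enzyme, rate k1*[substrate]*[enzyme]/(1 + ([substrate]/Km1)) (9.76 mM, k = 2290 L mol⁻¹ min⁻¹)
    2 enzyme ⇌ resting dimer, settled at all times (K = 6.66 × 10⁵ L mol⁻¹)

Teal held 45.8% of target at 12.5 h and gained 32 points more by 25.0 h. The same rule on these two gains gives n = 0.520, higher than the ash reading, with teal's substrate down to 22.3% at 25.0 h.

For teal read at 10 h, the carried n gives 37.4%. The computed flask gives 37.6%.

All runs were computed with made-up constants; scatter was added.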